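## Structural features

Iridal is a monocyclic C30 seco-triterpenoid. Atoms are numbered C1 (aldehyde carbon), C2 (its alpha carbon), C3–C5 (hydroxypropyl arm, counted from oxygen), C6–C11 (the ring: C6 methine, C7 alkylidene carbon, C8, C9, C10 carbinol, C11 quaternary), with the chain starting at C12. The single cyclohexane ring carries an all-E homofarnesyl chain on C11, a 3-hydroxypropyl arm on C6 and an exocyclic, tetrasubstituted enal on C7. Three stereocentres stand in a row: C6 (R), C11 (S, quaternary, methyl plus chain) and C10 (S, tertiary carbinol with methyl). The C10 hydroxyl, the C11 methyl and the C6 arm lie on one ring face; the chain and the C10 methyl lie on the other. The C7=C2 alkene has the formyl group cis to C6 (Z), a geometry that a plain carbonyl olefination of a C7 ketone cannot be trusted to deliver. The fragile parts are the enal (conjugate addition, E/Z isomerisation, deconjugation), the tertiary alcohol next to a quaternary carbon (elimination, cation chemistry) and three electron-rich trisubstituted alkenes that exclude strong acid, electrophilic oxidants and hydrogenation. The real difficulty is the vicinal pair of fully substituted carbons C10/C11 with fixed relative configuration, flanked by the epimerisable C6, together with the alkene geometry. The key step exploits the cis relation between the C11 methyl and the C10 hydroxyl: the methyl is delivered as CH2 by that hydroxyl across a C11=C6 ring alkene. The temporary cyclopropane then holds, in its C6–CH2 bond, the means to release a regiodefined C6 enolate for the C3–C5 arm once C7 is a ketone.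

## Logic of the disconnections

31 to 30: only the O–Si bond at C10 is cut. Keeping the tertiary alcohol masked to the end removes the one acidic, eliminable group from all organometallic steps. The forward step must cleave a hindered silyl ether without touching the enal.

30 to 28 to 27: the C1–C2 bond (formyl) and then the C2–CH3 bond are cut, which leads back to the gem-dibromoalkene 27. This turns the geometry problem into the order in which two identical halogens are replaced. The forward steps require that the first coupling picks the bromide remote from C6, and that bromine–lithium exchange in 28 (through 29) and formylation proceed with retention.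

27 to 25 to 24: the C3–O bond is cut (the terminal alkene is the latent primary alcohol) and then the C7=C2 bond, giving ketone 24. The terminal alkene is inert to everything before it and is the only monosubstituted alkene in the molecule. The forward steps need an olefination that works on a hindered, epimerisable ketone, and a borane that ignores three trisubstituted alkenes.

24 to 21 and 22: the C5–C6 bond is cut, and in the same retrosynthetic move the C11 methyl is reconnected to C6 as a cyclopropane. One functional group in 21 thus accounts for both the quaternary methyl and the regiodefined enolate 23. The forward step must cleave the exocyclic cyclopropane bond, not the ring-fusion bond, and alkylate 23 on the face anti to the chain before proton exchange.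

21 to 20 to 19 to 18: no skeletal bond is cut; the C10 silyl ether, the C7 oxidation level and the C7 silyl ether are adjusted. The C10 hydroxyl is left free only while it is needed as a directing group and is capped before the dissolving-metal and phosphorus–bromine steps. The forward steps must avoid acid, because both carbinol carbons of 18 and 19 are cyclopropylcarbinyl positions.

18 to 16 (key): the C11–CH2 and C6–CH2 bonds are cut. This removes the quaternary stereocentre and leaves a planar trisubstituted ring alkene next to the existing C10 carbinol. The forward step needs CH2 delivery cis to the C10 oxygen and no reaction at the three chain alkenes.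

16 to 15 to 14: the O–Si bond and then the C7–H bond are cut, back to enone 14. C7 is a temporary stereocentre; it is placed trans to the C10 hydroxyl so that the silyl ether lies on the face opposite to carbenoid delivery. The forward steps need 1,2-reduction and selective silylation of the secondary hydroxyl.

14 to 6 and 11: the C11–C12 bond is cut. This joins the intact C16 chain to the ring in one convergent step and moves the carbonyl from C11 to C7. The forward step needs 1,2-addition to a hindered vinylogous ester carbonyl next to a tertiary alkoxide, and hydrolysis mild enough for the polyene.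

11 to 9 to 7: the C10–O bond and then the C10–CH3 bond are cut, leaving a commercial vinylogous ester. Both bonds are made at the same alpha' carbon by enolate chemistry. The forward hydroxylation must distinguish the enolate faces by reagent control, since the substrate has no stereocentre.

6 to 5 to 3 to 2 to 1: the C–I bond is cut, then the one-carbon homologation is undone (C–O at the new terminus, then the terminal C=C bond). This traces the chain to 1 with both E alkenes already in place. The forward steps must not isomerise the 2E alkene and must hydroborate only the terminal vinyl group.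

## Other disconnections considered

Alternative 1: the cut is the C10–C11 bond between the two fully substituted carbons. In the forward direction SmI2 (divalent samarium) with HMPA and t-BuOH would reduce the methyl ketone of the open-chain keto enoate A1 to a ketyl, which adds 6-exo-trig to the beta carbon of the enoate and closes the ring to cyclohexanol A2.
- In its favour: ring, tertiary carbinol and quaternary carbon would form in one step. The usual anti relation between the samarium-bound oxygen and the ester arm corresponds to the required cis hydroxyl/methyl relation, so on this point it is the equal of the chosen plan.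
- Better than the chosen plan on one point: C6 is already in place before ring closure and does not depend on a late enolate alkylation.
- Against it: a radical has to attack a beta,beta-disubstituted acceptor to join two tetrasubstituted carbons, where simple ketyl reduction and pinacol coupling can compete. The C6/C7 pair in A1 needs its own acyclic asymmetric synthesis. The chain is present only as a CH2CO2Et stub, so the E-trisubstituted C14=C15 alkene must be built afterwards.
- Comparison: the chosen plan brings the chain intact from farnesol and relies on a concerted, chelate-controlled transfer, not a radical addition at a congested centre. The enal end-game would be the same in both, so Alternative 1 is longer overall.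

Alternative 2: the cut is the C7=C2 alkene, made within a temporary seven-membered ring that also contains a C1–C3 bond. In the forward direction the second-generation Grubbs catalyst (H2IMes)(PCy3)Cl2Ru=CHPh would join the exocyclic C7 methylene of diene A3 with its methacryloyl alkene, lose ethylene, and give the fused cycloheptenone A4.
- Better than the chosen plan on alkene geometry: the ring forces C1 and C6 to be cis, whereas the chosen plan must distinguish two bromides.
- Against it: ring-closing metathesis of two 1,1-disubstituted alkenes, one of them electron-poor, to a tetrasubstituted alkene is among the least favourable metathesis classes. The homofarnesyl alkenes could not be present under forcing conditions, so only a two-carbon stub is carried and the chain is attached late. The ring must then be reopened by oxidative cleavage of the C1–C3 bond, where alkyl migration next to an enone is not the preferred course.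
- Comparison: the stereotriad would still have to come from elsewhere, possibly from the same cyclopropane tactic. The chosen plan is shorter and uses only well-behaved reaction classes, at the price of a selectivity question in step 17.

Alternative 3: the cut is the C6–C7 bond. In the forward direction zirconocene (formally divalent zirconium, from Cp2ZrCl2 and two equivalents of n-BuLi) would couple the C11 vinyl group of the 1,7-enyne A5 with its methyl-capped alkyne, and I2 would cleave both C–Zr bonds to give diiodide A6.
- Better than the chosen plan on alkene geometry: syn carbometalation puts iodine, and later the formyl group, cis to C6 by mechanism.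
- Equal on convergence: trisubstituted alkenes do not engage zirconocene, so the chain could be carried.
- Against it: A5 is acyclic and already contains the vicinal quaternary C11 and tertiary C10 centres, which are much harder to set without the ring than by hydroxyl direction within it. The alkene partner sits on a quaternary carbon. The C6 configuration would depend on the small difference between methyl and chain in the zirconacycle, which is no more secure than the enolate alkylation of the chosen plan. The iodomethyl group of A6 is beta-branched, so the two-carbon extension to C3 would be slow, and the two C–I bonds must be told apart.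
- Comparison: the steps after A6 are few, but the burden is shifted to the synthesis of A5, and the chosen plan is expected to be shorter overall.

Key step: step 10

Assumption 1: the enantiomer of the dichlorocamphor-derived sulfonyloxaziridine is chosen to hydroxylate enolate 10 on the face that gives (6S)-11; face discrimination is assumed by analogy with the enolate of 2-methyl-1-tetralone.

Assumption 2: only the trans-1,4-diol 15 is carried forward; a cis epimer formed in step 8 differs only at C7, which becomes a ketone in step 12.

In names, homofarnesyl stands for (3E,7E)-4,8,12-trimethyltrideca-3,7,11-trien-1-yl.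

## Steps

Step 1
Reactants: 1 (2E,6E)-farnesol
Product: 2 (2E,6E)-3,7,11-trimethyldodeca-2,6,10-trienal (farnesal)
Conditions: TEMPO (10 mol %), PhI(OAc)2, CH2Cl2, rt
Reagents that add atoms: none
Why: Nitroxyl-catalysed oxidation of a primary allylic alcohol (oxoammonium mechanism) stops at the aldehyde and is mild enough to leave the 2E alkene and the trisubstituted chain alkenes unchanged.

Step 2
Reactants: 2 (2E,6E)-farnesal
Product: 3 (3E,7E)-4,8,12-trimethyltrideca-1,3,7,11-tetraene
Conditions: Ph3PCH3Br, n-BuLi, THF, 0 °C; then 2, 0 °C → rt
Reagents that add atoms: methyltriphenylphosphonium bromide, C[P+](c1ccccc1)(c1ccccc1)c1ccccc1.[Br-]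
Why: Wittig methylenation of the enal with the non-stabilised ylide adds the homologating carbon; the existing E alkenes take no part.

Step 3
Reactants: 3 (3E,7E)-4,8,12-trimethyltrideca-1,3,7,11-tetraene
Product: 5 (3E,7E)-4,8,12-trimethyltrideca-3,7,11-trien-1-ol (homofarnesol), via B-homofarnesyl-9-borabicyclo[3.3.1]nonane 4 (not isolated)
Conditions: 9-BBN, THF, 0 °C → rt; then NaOH, H2O2, 0 °C
Reagents that add atoms: hydrogen peroxide, OO
Why: Hydroboration–oxidation; the hindered dialkylborane adds anti-Markovnikov to the only monosubstituted alkene (the terminus of the diene) and ignores the trisubstituted ones, and oxidation with retention gives the primary alcohol.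

Step 4
Reactants: 5 homofarnesol
Product: 6 (3E,7E)-1-iodo-4,8,12-trimethyltrideca-3,7,11-triene (homofarnesyl iodide)
Conditions: I2, PPh3, imidazole, CH2Cl2, 0 °C → rt
Reagents that add atoms: iodine, II
Why: Appel-type iodination through the alkoxyphosphonium salt is an SN2 displacement at an unhindered primary carbon under nearly neutral conditions, so the alkenes are untouched.

Step 5
Reactants: 7 3-ethoxycyclohex-2-en-1-one
Product: 9 3-ethoxy-6-methylcyclohex-2-en-1-one (racemic), via lithium 5-ethoxycyclohexa-1,5-dien-1-olate 8 (not isolated)
Conditions: LiN(i-Pr)2, THF, −78 °C; MeI, −78 → 0 °C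
Reagents that add atoms: iodomethane, CI
Why: Kinetic deprotonation of the vinylogous ester occurs at the alpha' carbon (the future C10) and SN2 methylation follows there; the new stereocentre need not be controlled because it is flattened again in step 6.

Step 6
Reactants: 9 3-ethoxy-6-methylcyclohex-2-en-1-one
Product: 11 (6S)-3-ethoxy-6-hydroxy-6-methylcyclohex-2-en-1-one, via sodium 5-ethoxy-2-methylcyclohexa-1,5-dien-1-olate 10 (not isolated)
Conditions: NaN(SiMe3)2, THF, −78 °C; [(8,8-dichlorocamphoryl)sulfonyl]oxaziridine (enantiomer giving (6S)-11), −78 °C; then H2O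
Reagents that add atoms: [(8,8-dichlorocamphoryl)sulfonyl]oxaziridine (stereochemistry not shown), O=S1(=O)CC23CCC(C2(C)C)C(Cl)(Cl)C34ON14
Why: Enolate hydroxylation by electrophilic oxygen transfer from an N-sulfonyloxaziridine (Davis oxidation). The tetrasubstituted cross-conjugated sodium enolate resembles the 2-alkyl-1-tetralone enolates for which this reagent discriminates faces best, and the reagent alone decides which enolate face receives oxygen, setting C10 as S.

Step 7
Reactants: 6 homofarnesyl iodide, 11 (6S)-3-ethoxy-6-hydroxy-6-methylcyclohex-2-en-1-one
Product: 14 (4S)-4-hydroxy-3-homofarnesyl-4-methylcyclohex-2-en-1-one, via homofarnesyllithium 12 (not isolated), via dilithium dialkoxide adduct 13 (not isolated)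
Conditions: 6, t-BuLi (2 equiv), Et2O/pentane, −78 °C; then 11 (0.45 equiv relative to 6), THF, −78 → 0 °C; then 1 M HCl, THF, 0 °C → rt
Reagents that add atoms: water, O
Why: Iodine–lithium exchange gives the primary alkyllithium, whose first equivalent deprotonates the tertiary alcohol and whose second adds 1,2 to the vinylogous ester carbonyl. Cold dilute acid then hydrolyses the enol ether and eliminates the new tertiary hydroxyl to give the transposed enone (Stork–Danheiser sequence). C10 is not involved, and the acid is kept weak and cold so that the chain alkenes and the remaining tertiary alcohol survive.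

Step 8
Reactants: 14 (4S)-4-hydroxy-3-homofarnesyl-4-methylcyclohex-2-en-1-one
Product: 15 (1S,4S)-2-homofarnesyl-1-methylcyclohex-2-ene-1,4-diol
Conditions: NaBH4, CeCl3·7H2O, MeOH, −78 °C
Reagents that add atoms: none
Why: Luche 1,2-reduction of the enone. Axial hydride delivery to the half-chair that keeps the C10 methyl pseudoaxial (away from the C11 chain) should place the new hydroxyl trans to the tertiary one, and any cis epimer is removed here by chromatography.

Step 9
Reactants: 15 (1S,4S)-2-homofarnesyl-1-methylcyclohex-2-ene-1,4-diol
Product: 16 (1S,4S)-4-[(tert-butyldimethylsilyl)oxy]-2-homofarnesyl-1-methylcyclohex-2-en-1-ol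
Conditions: TBSCl, imidazole, DMF, 0 °C → rt
Reagents that add atoms: tert-butyldimethylsilyl chloride, CC(C)(C)[Si](C)(C)Cl
Why: Only the secondary allylic hydroxyl is silylated, because the tertiary hydroxyl next to a fully substituted carbon is too hindered for the chloride/imidazole reagent. This leaves the C10 hydroxyl as the only free, zinc-binding oxygen.

Step 10
Reactants: 16 (1S,4S)-4-[(tert-butyldimethylsilyl)oxy]-2-homofarnesyl-1-methylcyclohex-2-en-1-ol
Product: 18 (1R,2S,5S,6S)-5-[(tert-butyldimethylsilyl)oxy]-1-homofarnesyl-2-methylbicyclo[4.1.0]heptan-2-ol, via ethylzinc alkoxide 17 (not isolated)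
Conditions: Et2Zn (3 equiv), CH2Cl2, −20 °C; then CH2I2 (3 equiv), −20 → 0 °C; then pH 7 buffer
Reagents that add atoms: diiodomethane, ICI
Why: Et2Zn deprotonates the C10 hydroxyl to the ethylzinc alkoxide 17, which binds the (iodomethyl)zinc carbenoid formed from further Et2Zn and CH2I2 and holds it over the adjacent C11=C6 alkene. Methylene is transferred through a concerted, stereospecific [2+1] (butterfly-type) transition state, so the C11–CH2 and C6–CH2 bonds form on the same alkene face and the three-membered ring closes in one suprafacial event, not stepwise. The closest known reaction type is the hydroxyl-directed Simmons–Smith cyclopropanation (Furukawa variant) of cyclic allylic alcohols, which also works with tertiary carbinols. Both new stereocentres are controlled by the C10 oxygen: CH2 arrives on the face carrying the zinc alkoxide, which makes C11 quaternary with the future methyl cis to the hydroxyl (1R) and fixes C6 (6S) through the cis ring fusion. The step needs facial selectivity and chemoselectivity. The face is secured because the only oxygen able to bind zinc is the C10 alkoxide; the C7 oxygen is buried under the tert-butyldimethylsilyl group and, in this trans epimer, lies on the opposite face where it cannot hinder delivery. Chemoselectivity over the three trisubstituted chain alkenes rests on the large rate advantage of the alkoxide-bound alkene (the nearest chain alkene is four bonds from the carbinol carbon) and on limiting the carbenoid to about three equivalents at −20 to 0 °C. The buffered quench removes ZnI2 before it can ionise the cyclopropylcarbinyl C–O bonds.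

Step 11
Reactants: 18 (1R,2S,5S,6S)-5-[(tert-butyldimethylsilyl)oxy]-1-homofarnesyl-2-methylbicyclo[4.1.0]heptan-2-ol
Product: 19 (1R,2S,5S,6S)-1-homofarnesyl-2-methylbicyclo[4.1.0]heptane-2,5-diol
Conditions: n-Bu4NF, THF, 0 °C → rt
Reagents that add atoms: none
Why: Fluoride cleaves the secondary silyl ether under basic, non-acidic conditions, chosen because both carbinol carbons are cyclopropylcarbinyl positions that would ionise and rearrange in acid.

Step 12
Reactants: 19 (1R,2S,5S,6S)-1-homofarnesyl-2-methylbicyclo[4.1.0]heptane-2,5-diol
Product: 20 (1S,5S,6R)-5-hydroxy-6-homofarnesyl-5-methylbicyclo[4.1.0]heptan-2-one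
Conditions: n-Pr4N[RuO4] (5 mol %), NMO, 4 Å MS, CH2Cl2, rt
Reagents that add atoms: none
Why: Ley–Griffith oxidation (catalytic perruthenate with an N-oxide as terminal oxidant) converts the secondary alcohol into the ketone under neutral conditions; the tertiary alcohol cannot be oxidised and the isolated alkenes are inert.

Step 13
Reactants: 20 (1S,5S,6R)-5-hydroxy-6-homofarnesyl-5-methylbicyclo[4.1.0]heptan-2-one
Product: 21 (1S,5S,6R)-6-homofarnesyl-5-methyl-5-[(triethylsilyl)oxy]bicyclo[4.1.0]heptan-2-one
Conditions: Et3SiOTf, 2,6-lutidine, CH2Cl2, −78 → 0 °C
Reagents that add atoms: triethylsilyl trifluoromethanesulfonate, CC[Si](CC)(CC)OS(=O)(=O)C(F)(F)F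
Why: A silyl triflate with a hindered pyridine base silylates even this neopentyl-type tertiary alcohol at low temperature, while 2,6-lutidine is too weak to convert the ketone into a silyl enol ether. The ether removes the only acidic proton before the dissolving-metal step and protects C10 from the phosphorus–bromine reagents of step 15.

Step 14
Reactants: 21 (1S,5S,6R)-6-homofarnesyl-5-methyl-5-[(triethylsilyl)oxy]bicyclo[4.1.0]heptan-2-one, 22 allyl bromide
Product: 24 (2S,3S,4S)-3-homofarnesyl-3,4-dimethyl-2-(prop-2-en-1-yl)-4-[(triethylsilyl)oxy]cyclohexan-1-one, via lithium enolate 23 (not isolated)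
Conditions: Li (2.2 equiv), NH3(l)/THF, t-BuOH (1 equiv), −78 °C; then 22 (5 equiv), −78 → −33 °C; then NH4Cl
Reagents that add atoms: none
Why: Dissolving-metal reduction of the cyclopropyl ketone cleaves the cyclopropane bond that overlaps best with the carbonyl pi system, the exocyclic C6–CH2 bond, so the CH2 becomes the C11 methyl (protonated by t-BuOH) and the regiodefined C6 lithium enolate 23 remains. SN2 allylation by 22 then takes place at C6 before proton exchange can move the enolate, on the face anti to the homofarnesyl arm of the adjacent quaternary carbon (cis to the C11 methyl), which sets C6 as required.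

Step 15
Reactants: 24 (2S,3S,4S)-3-homofarnesyl-3,4-dimethyl-2-(prop-2-en-1-yl)-4-[(triethylsilyl)oxy]cyclohexan-1-one
Product: 25 {[(1S,2S,3S)-4-(dibromomethylidene)-2-homofarnesyl-1,2-dimethyl-3-(prop-2-en-1-yl)cyclohexyl]oxy}triethylsilane
Conditions: CBr4, P(Oi-Pr)3, CH2Cl2, 0 °C → rt
Reagents that add atoms: carbon tetrabromide, BrC(Br)(Br)Br
Why: Ramirez-type dibromomethylenation with the phosphite-derived ylide (a Horner–Wadsworth–Emmons-like variant that is more reactive towards alpha-branched ketones than the triphenylphosphine version) converts C7=O into C7=CBr2. The medium is not basic, so C6 is not epimerised, and the silyl ether and the isolated alkenes are inert.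

Step 16
Reactants: 25 {[(1S,2S,3S)-4-(dibromomethylidene)-2-homofarnesyl-1,2-dimethyl-3-(prop-2-en-1-yl)cyclohexyl]oxy}triethylsilane
Product: 27 3-[(1S,2S,3S)-6-(dibromomethylidene)-2-homofarnesyl-2,3-dimethyl-3-[(triethylsilyl)oxy]cyclohexyl]propan-1-ol, via B-alkyl-9-borabicyclo[3.3.1]nonane 26 (not isolated)
Conditions: 9-BBN, THF, 0 °C → rt; then NaOH, H2O2, 0 °C
Reagents that add atoms: hydrogen peroxide, OO
Why: 9-BBN hydroborates only the monosubstituted terminal alkene (anti-Markovnikov); the three trisubstituted chain alkenes and the tetrasubstituted, electron-poor dibromoalkene are far less reactive. Oxidation with retention gives the C3 primary alcohol, and no carbonyl reduction can compete because the ketone is already gone.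

Step 17
Reactants: 27 3-[(1S,2S,3S)-6-(dibromomethylidene)-2-homofarnesyl-2,3-dimethyl-3-[(triethylsilyl)oxy]cyclohexyl]propan-1-ol
Product: 28 3-[(1S,2S,3S,6Z)-6-(1-bromoethylidene)-2-homofarnesyl-2,3-dimethyl-3-[(triethylsilyl)oxy]cyclohexyl]propan-1-ol
Conditions: Me2Zn (3 equiv), Pd(DPEphos)Cl2 (5 mol %), THF/DMF, 0 → 40 °C
Reagents that add atoms: dimethylzinc, C[Zn]C
Why: Negishi coupling: zerovalent palladium inserts into the less hindered C–Br bond, the one cis to the C8 methylene and remote from the branched C6, whose arm is held pseudoaxial by allylic strain and shields the other bromide. Methyl transfer from zinc and reductive elimination proceed with retention, so the methyl ends up cis to C8. The wide-bite-angle bidentate ligand disfavours a second coupling, and the free hydroxyl is merely converted into its zinc alkoxide.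

Step 18
Reactants: 28 3-[(1S,2S,3S,6Z)-6-(1-bromoethylidene)-2-homofarnesyl-2,3-dimethyl-3-[(triethylsilyl)oxy]cyclohexyl]propan-1-ol
Product: 30 (2Z)-2-[(2R,3S,4S)-3-homofarnesyl-2-(3-hydroxypropyl)-3,4-dimethyl-4-[(triethylsilyl)oxy]cyclohexylidene]propanal, via dilithio alkoxide-alkenyllithium 29 (not isolated)
Conditions: MeLi (1.05 equiv), THF, −78 °C; t-BuLi (2.1 equiv), −78 °C; DMF, −78 → 0 °C; then H2O
Reagents that add atoms: N,N-dimethylformamide, CN(C)C=O
Why: MeLi first converts the hydroxyl into its lithium alkoxide so that no proton source remains. Bromine–lithium exchange with t-BuLi then gives the configurationally stable alkenyllithium 29 with retention, and formylation with DMF places the aldehyde where bromine was, cis to C6, which is the Z enal.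

Step 19
Reactants: 30 (2Z)-2-[(2R,3S,4S)-3-homofarnesyl-2-(3-hydroxypropyl)-3,4-dimethyl-4-[(triethylsilyl)oxy]cyclohexylidene]propanal
Product: 31 iridal, (2Z)-2-[(2R,3S,4S)-4-hydroxy-3-homofarnesyl-2-(3-hydroxypropyl)-3,4-dimethylcyclohexylidene]propanal
Conditions: HF·pyridine, pyridine, THF, 0 °C → rt
Reagents that add atoms: none
Why: Fluoride cleaves the Si–O bond of the tertiary triethylsilyl ether. Pyridine-buffered HF avoids both the basicity of free fluoride, which could isomerise or deconjugate the enal, and strong acid, which would endanger the tertiary alcohol and the polyene; no stereocentre or alkene is touched.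

## Compound list

1 | (2E,6E)-3,7,11-trimethyldodeca-2,6,10-trien-1-ol, (2E,6E)-farnesol | CC(C)=CCC/C(C)=C/CC/C(C)=C/CO | starting material
2 | (2E,6E)-3,7,11-trimethyldodeca-2,6,10-trienal, farnesal | CC(C)=CCC/C(C)=C/CC/C(C)=C/C=O | intermediate
3 | (3E,7E)-4,8,12-trimethyltrideca-1,3,7,11-tetraene | CC(C)=CCC/C(C)=C/CC/C(C)=C/C=C | intermediate
4 | 9-homofarnesyl-9-borabicyclo[3.3.1]nonane (not isolated) | CC(C)=CCC/C(C)=C/CC/C(C)=C/CCB1C2CCCC1CCC2 | intermediate
5 | (3E,7E)-4,8,12-trimethyltrideca-3,7,11-trien-1-ol, homofarnesol | CC(C)=CCC/C(C)=C/CC/C(C)=C/CCO | intermediate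
6 | (3E,7E)-1-iodo-4,8,12-trimethyltrideca-3,7,11-triene, homofarnesyl iodide | CC(C)=CCC/C(C)=C/CC/C(C)=C/CCI | intermediate
7 | 3-ethoxycyclohex-2-en-1-one | CCOC1=CC(=O)CCC1 | starting material
8 | lithium 5-ethoxycyclohexa-1,5-dien-1-olate (not isolated) | CCOC1=CC(O[Li])=CCC1 | intermediate
9 | 3-ethoxy-6-methylcyclohex-2-en-1-one (racemic) | CCOC1=CC(=O)C(C)CC1 | intermediate
10 | sodium 5-ethoxy-2-methylcyclohexa-1,5-dien-1-olate (not isolated) | CCOC1=CC(O[Na])=C(C)CC1 | intermediate
11 | (6S)-3-ethoxy-6-hydroxy-6-methylcyclohex-2-en-1-one | CCOC1=CC(=O)[C@@](C)(O)CC1 | intermediate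
12 | homofarnesyllithium (not isolated) | CC(C)=CCC/C(C)=C/CC/C(C)=C/CC[Li] | intermediate
13 | dilithium (1S)-4-ethoxy-2-homofarnesyl-1-methylcyclohex-3-ene-1,2-diolate, C2 configuration undefined (not isolated) | CC(C)=CCC/C(C)=C/CC/C(C)=C/CCC1(O[Li])C=C(OCC)CC[C@]1(C)O[Li] | intermediate
14 | (4S)-4-hydroxy-3-homofarnesyl-4-methylcyclohex-2-en-1-one | CC(C)=CCC/C(C)=C/CC/C(C)=C/CCC1=CC(=O)CC[C@]1(C)O | intermediate
15 | (1S,4S)-2-homofarnesyl-1-methylcyclohex-2-ene-1,4-diol | CC(C)=CCC/C(C)=C/CC/C(C)=C/CCC1=C[C@@H](O)CC[C@]1(C)O | intermediate
16 | (1S,4S)-4-[(tert-butyldimethylsilyl)oxy]-2-homofarnesyl-1-methylcyclohex-2-en-1-ol | CC(C)=CCC/C(C)=C/CC/C(C)=C/CCC1=C[C@@H](O[Si](C)(C)C(C)(C)C)CC[C@]1(C)O | intermediate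
17 | ethylzinc alkoxide of 16 at the C10 oxygen (not isolated) | CC(C)=CCC/C(C)=C/CC/C(C)=C/CCC1=C[C@@H](O[Si](C)(C)C(C)(C)C)CC[C@]1(C)O[Zn]CC | intermediate
18 | (1R,2S,5S,6S)-5-[(tert-butyldimethylsilyl)oxy]-1-homofarnesyl-2-methylbicyclo[4.1.0]heptan-2-ol | CC(C)=CCC/C(C)=C/CC/C(C)=C/CC[C@@]12C[C@@H]1[C@@H](O[Si](C)(C)C(C)(C)C)CC[C@]2(C)O | intermediate
19 | (1R,2S,5S,6S)-1-homofarnesyl-2-methylbicyclo[4.1.0]heptane-2,5-diol | CC(C)=CCC/C(C)=C/CC/C(C)=C/CC[C@@]12C[C@@H]1[C@@H](O)CC[C@]2(C)O | intermediate
20 | (1S,5S,6R)-5-hydroxy-6-homofarnesyl-5-methylbicyclo[4.1.0]heptan-2-one | CC(C)=CCC/C(C)=C/CC/C(C)=C/CC[C@@]12C[C@@H]1C(=O)CC[C@]2(C)O | intermediate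
21 | (1S,5S,6R)-6-homofarnesyl-5-methyl-5-[(triethylsilyl)oxy]bicyclo[4.1.0]heptan-2-one | CC(C)=CCC/C(C)=C/CC/C(C)=C/CC[C@@]12C[C@@H]1C(=O)CC[C@]2(C)O[Si](CC)(CC)CC | intermediate
22 | 3-bromoprop-1-ene, allyl bromide | C=CCBr | starting material
23 | lithium (3S,4S)-3-homofarnesyl-3,4-dimethyl-4-[(triethylsilyl)oxy]cyclohex-1-en-1-olate (not isolated) | CC(C)=CCC/C(C)=C/CC/C(C)=C/CC[C@@]1(C)C=C(O[Li])CC[C@]1(C)O[Si](CC)(CC)CC | intermediate
24 | (2S,3S,4S)-3-homofarnesyl-3,4-dimethyl-2-(prop-2-en-1-yl)-4-[(triethylsilyl)oxy]cyclohexan-1-one | CC(C)=CCC/C(C)=C/CC/C(C)=C/CC[C@@]1(C)[C@H](CC=C)C(=O)CC[C@]1(C)O[Si](CC)(CC)CC | intermediate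
25 | {[(1S,2S,3S)-4-(dibromomethylidene)-2-homofarnesyl-1,2-dimethyl-3-(prop-2-en-1-yl)cyclohexyl]oxy}triethylsilane | CC(C)=CCC/C(C)=C/CC/C(C)=C/CC[C@@]1(C)[C@H](CC=C)C(=C(Br)Br)CC[C@]1(C)O[Si](CC)(CC)CC | intermediate
26 | 9-BBN adduct of 25 at the terminal carbon of the allyl group (not isolated) | CC(C)=CCC/C(C)=C/CC/C(C)=C/CC[C@@]1(C)[C@H](CCCB2C3CCCC2CCC3)C(=C(Br)Br)CC[C@]1(C)O[Si](CC)(CC)CC | intermediate
27 | 3-[(1S,2S,3S)-6-(dibromomethylidene)-2-homofarnesyl-2,3-dimethyl-3-[(triethylsilyl)oxy]cyclohexyl]propan-1-ol | CC(C)=CCC/C(C)=C/CC/C(C)=C/CC[C@@]1(C)[C@H](CCCO)C(=C(Br)Br)CC[C@]1(C)O[Si](CC)(CC)CC | intermediate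
28 | 3-[(1S,2S,3S,6Z)-6-(1-bromoethylidene)-2-homofarnesyl-2,3-dimethyl-3-[(triethylsilyl)oxy]cyclohexyl]propan-1-ol | CC(C)=CCC/C(C)=C/CC/C(C)=C/CC[C@@]1(C)[C@H](CCCO)/C(=C(/C)Br)CC[C@]1(C)O[Si](CC)(CC)CC | intermediate
29 | dilithio derivative of 28: lithium alkoxide at the C3 oxygen, lithium in place of bromine, alkene geometry retained (not isolated) | CC(C)=CCC/C(C)=C/CC/C(C)=C/CC[C@@]1(C)[C@H](CCCO[Li])/C(=C(/C)[Li])CC[C@]1(C)O[Si](CC)(CC)CC | intermediate
30 | (2Z)-2-[(2R,3S,4S)-3-homofarnesyl-2-(3-hydroxypropyl)-3,4-dimethyl-4-[(triethylsilyl)oxy]cyclohexylidene]propanal | CC(C)=CCC/C(C)=C/CC/C(C)=C/CC[C@@]1(C)[C@H](CCCO)/C(=C(/C)C=O)CC[C@]1(C)O[Si](CC)(CC)CC | intermediate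
31 | iridal, (2Z)-2-[(2R,3S,4S)-4-hydroxy-3-homofarnesyl-2-(3-hydroxypropyl)-3,4-dimethylcyclohexylidene]propanal | CC(C)=CCC/C(C)=C/CC/C(C)=C/CC[C@@]1(C)[C@H](CCCO)/C(=C(/C)C=O)CC[C@]1(C)O | target

## Step count and risks

Total: 19 steps. Longest linear sequence: 17 steps (steps 1–4 and 7–19, from 1); the ring branch (steps 5 and 6) joins at step 7.

Step 10 (key step). The most likely failure is loss of chemoselectivity. If the hindered tertiary zinc alkoxide delivers CH2 slowly, excess carbenoid begins to cyclopropanate the electron-rich trisubstituted chain alkenes. A long exposure to ZnI2 also risks ionisation of the cyclopropylcarbinyl C–O bonds. The fallback changes the approach from an electrophilic carbenoid on the allylic alcohol to a nucleophilic methylene donor on the enone. It sets out from 14, which is treated with dimethylsulfoxonium methylide (Me3S(O)I, NaH, DMSO, rt). This Michael-initiated ring closure (Corey–Chaykovsky cyclopropanation) is specific for the conjugated alkene and should add at C11 anti to the pseudoaxial C10 methyl, on the hydroxyl face. It comes back to the route at 20, bypassing steps 8 to 12, and creates no compound outside the numbered list (F0). Its weak point is that face selection rests on the size difference between methyl and hydroxyl and not on chelation, which is why it is the reserve and not the plan.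

Step 6. The most likely failure is insufficient enantioface discrimination in oxygen transfer to the tetrasubstituted enolate, because the vinylogous ester is only an analogue of the aryl ketones for which the reagent is proven. The fallback replaces reagent control by classical resolution. It sets out from 15 of insufficient enantiomeric purity, whose secondary hydroxyl is esterified with (2S)-2-methoxy-2-phenylacetic acid (DCC, catalytic DMAP, CH2Cl2, 0 °C). The diastereomeric esters are separated by chromatography or crystallisation, and the ester of the desired diol, (1S,4S)-4-hydroxy-3-homofarnesyl-4-methylcyclohex-2-en-1-yl (2S)-2-methoxy-2-phenylacetate F1, is hydrolysed (LiOH, THF/H2O). It comes back to the route at 15.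

Step 14. The most likely failures are poor facial selectivity in the alkylation of 23, whose reacting carbon is flanked by the quaternary C11, and proton exchange between product and enolate that leads to regio-scrambling or dialkylation. The fallback replaces the SN2 alkylation by a palladium-mediated allyl transfer. It sets out from 21, from which enolate 23 is generated as before; after removal of NH3 it is O-acylated with allyl chloroformate to the enol carbonate (3S,4S)-3-homofarnesyl-3,4-dimethyl-4-[(triethylsilyl)oxy]cyclohex-1-en-1-yl prop-2-en-1-yl carbonate F2. Pd2(dba)3 with a chiral diphosphine (Trost ligand) in THF then effects decarboxylative Tsuji–Trost allylation. The enolate is released only within the allylpalladium ion pair, so regiochemistry is fixed, and the ligand enantiomer can be chosen to reinforce or override the substrate bias. It comes back to the route at 24.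

Step 17. The most likely failure is insufficient site discrimination between the two C–Br bonds in oxidative addition, since both are flanked by ring carbons, or a second methylation. The fallback reverses the order of the two substitutions so that the first event selects the more hindered bromide. It sets out from 27, which is converted into its lithium alkoxide (MeLi) and then treated with n-BuLi at −105 °C in THF/Et2O/pentane. Kinetic bromine–lithium exchange at the more congested bromide cis to C6 (relief of strain, assisted by the nearby side-chain alkoxide) should give the alpha-bromoalkenyllithium carbenoid F3, and DMF then gives (2E)-2-bromo-2-[(2S,3S,4S)-3-homofarnesyl-2-(3-hydroxypropyl)-3,4-dimethyl-4-[(triethylsilyl)oxy]cyclohexylidene]acetaldehyde F4. Suzuki–Miyaura methylation of this activated alpha-bromo enal (trimethylboroxine, Pd(dppf)Cl2, K2CO3, dioxane/H2O) proceeds with retention. It comes back to the route at 30.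

## Further compounds

F0 | step 10 | none | none
F1 | step 6 | (1S,4S)-4-hydroxy-3-homofarnesyl-4-methylcyclohex-2-en-1-yl (2S)-2-methoxy-2-phenylacetate | CC(C)=CCC/C(C)=C/CC/C(C)=C/CCC1=C[C@@H](OC(=O)[C@@H](OC)c2ccccc2)CC[C@]1(C)O
F2 | step 14 | (3S,4S)-3-homofarnesyl-3,4-dimethyl-4-[(triethylsilyl)oxy]cyclohex-1-en-1-yl prop-2-en-1-yl carbonate | CC(C)=CCC/C(C)=C/CC/C(C)=C/CC[C@@]1(C)C=C(OC(=O)OCC=C)CC[C@]1(C)O[Si](CC)(CC)CC
F3 | step 17 | alpha-bromoalkenyllithium carbenoid from 27: lithium alkoxide at the C3 oxygen, lithium cis to C6, bromine cis to C8 | CC(C)=CCC/C(C)=C/CC/C(C)=C/CC[C@@]1(C)[C@H](CCCO[Li])/C(=C(/Br)[Li])CC[C@]1(C)O[Si](CC)(CC)CC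
F4 | step 17 | (2E)-2-bromo-2-[(2S,3S,4S)-3-homofarnesyl-2-(3-hydroxypropyl)-3,4-dimethyl-4-[(triethylsilyl)oxy]cyclohexylidene]acetaldehyde | CC(C)=CCC/C(C)=C/CC/C(C)=C/CC[C@@]1(C)[C@H](CCCO)/C(=C(/Br)C=O)CC[C@]1(C)O[Si](CC)(CC)CC
A1 | alternative 1 | ethyl (2E,4S,5S)-4-{3-[(tert-butyldimethylsilyl)oxy]propyl}-3-methyl-8-oxo-5-[(triethylsilyl)oxy]non-2-enoate | CCOC(=O)/C=C(\C)[C@H](CCCO[Si](C)(C)C(C)(C)C)[C@@H](O[Si](CC)(CC)CC)CCC(C)=O
A2 | alternative 1 | ethyl 2-[(1S,2S,5S,6S)-6-{3-[(tert-butyldimethylsilyl)oxy]propyl}-2-hydroxy-1,2-dimethyl-5-[(triethylsilyl)oxy]cyclohexyl]acetate | CCOC(=O)C[C@@]1(C)[C@H](CCCO[Si](C)(C)C(C)(C)C)[C@@H](O[Si](CC)(CC)CC)CC[C@]1(C)O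
A3 | alternative 2 | 6-[(1R,2S,3S)-2-{2-[(tert-butyldimethylsilyl)oxy]ethyl}-3-hydroxy-2,3-dimethyl-6-methylidenecyclohexyl]-2-methylhex-1-en-3-one | CC(C)(C)[Si](C)(C)OCC[C@@]1(C)[C@H](CCCC(=O)C(C)=C)C(=C)CC[C@]1(C)O
A4 | alternative 2 | (3S,4S,4aR)-4-{2-[(tert-butyldimethylsilyl)oxy]ethyl}-3-hydroxy-3,4,9-trimethyl-1,2,3,4,4a,5,6,7-octahydro-8H-benzo[7]annulen-8-one | CC(C)(C)[Si](C)(C)OCC[C@@]1(C)[C@@H]2CCCC(=O)C(C)=C2CC[C@]1(C)O
A5 | alternative 3 | triethylsilyl ether of (6S,7S,10E,14E)-7-ethenyl-6,7,11,15,19-pentamethylicosa-10,14,18-trien-2-yn-6-ol | CC(C)=CCC/C(C)=C/CC/C(C)=C/CC[C@@](C)(C=C)[C@](C)(CCC#CC)O[Si](CC)(CC)CC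
A6 | alternative 3 | triethyl{[(1S,2S,3S,4Z)-2-homofarnesyl-4-(1-iodoethylidene)-3-(iodomethyl)-1,2-dimethylcyclohexyl]oxy}silane | CC(C)=CCC/C(C)=C/CC/C(C)=C/CC[C@@]1(C)[C@H](CI)/C(=C(/C)I)CC[C@]1(C)O[Si](CC)(CC)CC
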